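Chain numbering: C1 is the ring carbon bearing the guaiacyl group, C7 the ArCH2 carbon, and the ring oxygen links C1 and C5. The enabling feature is that C2–C3(O)–C4 is an acetone unit lying between two oxygen-bearing carbons, C1 and C5, each of which can be traced back to an aldehyde carbonyl carbon.
Retrosynthesis: with C3 returned to a ketone and an ester placed on C2, the cuts are C1–O, C1–C2 and C4–C5. They leave the bis-silyl dienol ether of methyl acetoacetate (C2–C4), O-benzylvanillin (C1) and an (R)-2-silyloxy-3-arylpropanal (C5–C7) made from O-benzyl-D-tyrosine.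
Forward: the diene (2 steps) and the aldehyde (4 steps) are made separately. In one flask the chain is joined at C4–C5, then at C1–C2, and the only ring, the tetrahydropyran, closes last through C1–O. Decarboxylation, ketone reduction, desilylation and debenzylation follow.
Stereochemistry: C6 comes from D-tyrosine (diazotisation with retention), C5 from Felkin–Anh addition to the α-silyloxy aldehyde (anti to C6), C1 from the reversible, thermodynamically controlled ring closure (2,6-cis), and C3 from axial hydride attack on the locked pyranone.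

Key step: step 7

Remark: O-benzyl-D-tyrosine is taken as a catalogue amino acid derivative; the key-step product and the keto acid derived from it are drawn as enol tautomers, which stand for the keto–enol mixture.

Step 1
Reactants: 1 methyl acetoacetate
Product: 2 methyl 3-(trimethylsilyloxy)but-2-enoate (E/Z mixture)
Conditions: Me3SiCl, Et3N, hexane, rt
Reagents that add atoms: chlorotrimethylsilane, C[Si](C)(C)Cl
Why: Et3N/Me3SiCl O-silylates the enol of the β-keto ester (silyl enol ether formation), which masks the ketone and leaves the γ-methyl group as the only acidic site for step 2; no stereocentre is involved.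

Step 2
Reactants: 2 methyl 3-(trimethylsilyloxy)but-2-enoate
Product: 3 1-methoxy-1,3-bis(trimethylsilyloxy)buta-1,3-diene (bis-silyl dienol ether of methyl acetoacetate, E/Z mixture)
Conditions: LiN(i-Pr)2 (commercial solution), THF, −78 °C; then Me3SiCl, −78 → 0 °C
Reagents that add atoms: chlorotrimethylsilane, C[Si](C)(C)Cl
Why: LiN(i-Pr)2 removes a γ-proton of the vinylogous ester and the dienolate is trapped on oxygen by Me3SiCl (silyl ketene acetal formation), giving the electron-rich diene whose terminal CH2 becomes C4 of the chain; the double-bond geometry is of no consequence.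

Step 3
Reactants: 4 O-benzyl-D-tyrosine, (R)-2-amino-3-[4-(benzyloxy)phenyl]propanoic acid
Product: 5 (R)-3-[4-(benzyloxy)phenyl]-2-hydroxypropanoic acid
Conditions: NaNO2, 1 M aq. H2SO4, 1,4-dioxane, 0 °C → rt
Reagents that add atoms: water, O
Why: Diazotisation–hydrolysis of an α-amino acid replaces NH2 by OH with net retention (the carboxylate displaces N2 from the back and water then displaces the carboxylate, two inversions), so the R centre of 4 becomes the R carbinol (future C6), and the benzyl ether keeps the phenol ring from being nitrosated.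

Step 4
Reactants: 5 (R)-3-[4-(benzyloxy)phenyl]-2-hydroxypropanoic acid
Product: 6 methyl (R)-3-[4-(benzyloxy)phenyl]-2-hydroxypropanoate
Conditions: MeOH, cat. H2SO4, 65 °C
Reagents that add atoms: methanol, CO
Why: Fischer esterification in excess methanol; the carbinol centre is not touched and the aryl benzyl ether tolerates the catalytic acid.

Step 5
Reactants: 6 methyl (R)-3-[4-(benzyloxy)phenyl]-2-hydroxypropanoate
Product: 7 methyl (R)-3-[4-(benzyloxy)phenyl]-2-(tert-butyldiphenylsilyloxy)propanoate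
Conditions: t-BuPh2SiCl, imidazole, cat. DMAP, DMF, rt
Reagents that add atoms: tert-butyl(chloro)diphenylsilane, CC(C)(C)[Si](Cl)(c1ccccc1)c1ccccc1
Why: Silyl chloride/imidazole silylation of the secondary alcohol; the tert-butyldiphenylsilyl ether is chosen because it is bulky and weakly basic, hence non-chelating in step 7, and should survive CF3CO2H and 160 °C later on.

Step 6
Reactants: 7 methyl (R)-3-[4-(benzyloxy)phenyl]-2-(tert-butyldiphenylsilyloxy)propanoate
Product: 8 (R)-3-[4-(benzyloxy)phenyl]-2-(tert-butyldiphenylsilyloxy)propanal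
Conditions: i-Bu2AlH (1.1 equiv), CH2Cl2, −78 °C; MeOH, then aq. potassium sodium tartrate
Reagents that add atoms: none
Why: i-Bu2AlH half-reduction of an α-oxygenated ester at −78 °C halts at the tetrahedral aluminium alkoxide, which releases the aldehyde only on work-up, so over-reduction is held back; the aldehyde is used crude and at once to keep the α-centre intact.

Step 7
Reactants: 8 (R)-3-[4-(benzyloxy)phenyl]-2-(tert-butyldiphenylsilyloxy)propanal; 3 1-methoxy-1,3-bis(trimethylsilyloxy)buta-1,3-diene; 9 4-(benzyloxy)-3-methoxybenzaldehyde (O-benzylvanillin)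
Product: 12 methyl (2S,6S)-2-[4-(benzyloxy)-3-methoxyphenyl]-6-[(1R)-2-[4-(benzyloxy)phenyl]-1-(tert-butyldiphenylsilyloxy)ethyl]-4-hydroxy-5,6-dihydro-2H-pyran-3-carboxylate (2,6-cis; enol tautomer of the 4-oxotetrahydropyran-3-carboxylate), via δ-hydroxy-β-keto ester 10 (not isolated), via arylidene β-keto ester 11 (not isolated)
Conditions: 8, TiCl4 (1.1 equiv), CH2Cl2, −78 °C, then 3 (1.3 equiv), 1 h; then 9, CF3CO2H, −78 °C → rt
Reagents that add atoms: none
Why: TiCl4-bound 8 is attacked by the terminal carbon of diene 3 in a vinylogous Mukaiyama aldol addition (C4–C5), CF3CO2H frees δ-hydroxy-β-keto ester 10, its C2 methylene condenses with 9 (Knoevenagel, C1–C2) to arylidene 11, and the C5 hydroxyl finally adds to the arylidene carbon (C1–O). The closest known reaction type is the one-pot Maitland–Japp synthesis of tetrahydropyran-4-ones from a bis-silyl dienol ether of an acetoacetate and two different aldehydes. The single ring, the tetrahydropyran, closes by a 6-endo-trig oxa-Michael addition. C5 is set in the aldol step by Felkin–Anh addition to the α-silyloxy aldehyde, anti to the C6 oxygen, and C1 is set by the reversible oxa-Michael closure under thermodynamic control, which leaves the aryl group and the side chain both equatorial (2,6-cis). The step needs non-chelation facial selectivity, secured by the bulky and weakly basic tert-butyldiphenylsilyl ether that titanium cannot bridge, and it needs the two aldehydes to keep their roles, secured by adding non-enolisable 9 only after 8 has been consumed. The electron-rich aryl group on C1 and the doubly activated C2 keep the C1–O bond labile, so a kinetically formed trans isomer can drain into the cis product while C5 stays fixed.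

Step 8
Reactants: 12 methyl (2S,6S)-2-[4-(benzyloxy)-3-methoxyphenyl]-6-[(1R)-2-[4-(benzyloxy)phenyl]-1-(tert-butyldiphenylsilyloxy)ethyl]-4-hydroxy-5,6-dihydro-2H-pyran-3-carboxylate
Product: 14 (2R,6S)-2-[4-(benzyloxy)-3-methoxyphenyl]-6-[(1R)-2-[4-(benzyloxy)phenyl]-1-(tert-butyldiphenylsilyloxy)ethyl]tetrahydro-4H-pyran-4-one (2,6-cis), via β-keto acid 13 (not isolated)
Conditions: DMF–H2O (10:1), 160 °C, microwave
Reagents that add atoms: none
Why: Hydrolytic decarbomethoxylation of a β-keto ester (Krapcho-type, salt-free): hot water cleaves the activated methyl ester to keto acid 13, which loses CO2 through its cyclic six-centre transition state, while the neutral medium should leave silyl and benzyl ethers alone and the 2,6-cis arrangement, being the stable one, should persist.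

Step 9
Reactants: 14 (2R,6S)-2-[4-(benzyloxy)-3-methoxyphenyl]-6-[(1R)-2-[4-(benzyloxy)phenyl]-1-(tert-butyldiphenylsilyloxy)ethyl]tetrahydro-4H-pyran-4-one
Product: 15 (2R,4R,6S)-2-[4-(benzyloxy)-3-methoxyphenyl]-6-[(1R)-2-[4-(benzyloxy)phenyl]-1-(tert-butyldiphenylsilyloxy)ethyl]tetrahydro-2H-pyran-4-ol (all-cis ring)
Conditions: NaBH4, MeOH–CH2Cl2, −20 → 0 °C
Reagents that add atoms: none
Why: Borohydride reduction of the conformationally locked 2,6-diequatorial tetrahydropyran-4-one takes place by axial attack of the small hydride, which gives the equatorial C3 alcohol cis to both ring substituents (the R centre of the target).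

Step 10
Reactants: 15 (2R,4R,6S)-2-[4-(benzyloxy)-3-methoxyphenyl]-6-[(1R)-2-[4-(benzyloxy)phenyl]-1-(tert-butyldiphenylsilyloxy)ethyl]tetrahydro-2H-pyran-4-ol
Product: 16 (2R,4R,6S)-2-[4-(benzyloxy)-3-methoxyphenyl]-6-[(1R)-2-[4-(benzyloxy)phenyl]-1-hydroxyethyl]tetrahydro-2H-pyran-4-ol
Conditions: Bu4NF, THF, rt
Reagents that add atoms: none
Why: Fluoride-mediated desilylation driven by the strong Si–F bond; benzyl ethers, the ring and all four stereocentres are inert to Bu4NF.

Step 11
Reactants: 16 (2R,4R,6S)-2-[4-(benzyloxy)-3-methoxyphenyl]-6-[(1R)-2-[4-(benzyloxy)phenyl]-1-hydroxyethyl]tetrahydro-2H-pyran-4-ol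
Product: 17 (2R,4R,6S)-2-(4-hydroxy-3-methoxyphenyl)-6-[(1R)-1-hydroxy-2-(4-hydroxyphenyl)ethyl]tetrahydro-2H-pyran-4-ol (CNP0116327.2)
Conditions: H2 (1 atm), 10% Pd/C, EtOAc–MeOH, rt
Reagents that add atoms: none
Why: Catalytic hydrogenolysis of the two aryl benzyl ethers over Pd/C is far faster than cleavage of the cyclic secondary benzylic C1–O bond, so stopping after two equivalents of H2 should release both phenols and leave the tetrahydropyran and its stereocentres intact.

Compound list
1 | methyl acetoacetate | COC(=O)CC(C)=O | starting material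
2 | methyl 3-(trimethylsilyloxy)but-2-enoate (E/Z mixture) | COC(=O)C=C(C)O[Si](C)(C)C | intermediate
3 | 1-methoxy-1,3-bis(trimethylsilyloxy)buta-1,3-diene (E/Z mixture) | COC(O[Si](C)(C)C)=CC(O[Si](C)(C)C)=C | intermediate
4 | O-benzyl-D-tyrosine, (R)-2-amino-3-[4-(benzyloxy)phenyl]propanoic acid | N[C@H](Cc1ccc(OCc2ccccc2)cc1)C(=O)O | starting material
5 | (R)-3-[4-(benzyloxy)phenyl]-2-hydroxypropanoic acid | O[C@H](Cc1ccc(OCc2ccccc2)cc1)C(=O)O | intermediate
6 | methyl (R)-3-[4-(benzyloxy)phenyl]-2-hydroxypropanoate | O[C@H](Cc1ccc(OCc2ccccc2)cc1)C(=O)OC | intermediate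
7 | methyl (R)-3-[4-(benzyloxy)phenyl]-2-(tert-butyldiphenylsilyloxy)propanoate | CC(C)(C)[Si](c1ccccc1)(c1ccccc1)O[C@H](Cc1ccc(OCc2ccccc2)cc1)C(=O)OC | intermediate
8 | (R)-3-[4-(benzyloxy)phenyl]-2-(tert-butyldiphenylsilyloxy)propanal | CC(C)(C)[Si](c1ccccc1)(c1ccccc1)O[C@H](Cc1ccc(OCc2ccccc2)cc1)C=O | intermediate
9 | 4-(benzyloxy)-3-methoxybenzaldehyde (O-benzylvanillin) | COc1cc(C=O)ccc1OCc1ccccc1 | starting material
10 | methyl (5S,6R)-7-[4-(benzyloxy)phenyl]-6-(tert-butyldiphenylsilyloxy)-5-hydroxy-3-oxoheptanoate (5,6-anti; not isolated) | COC(=O)CC(=O)C[C@@H]([C@H](O[Si](c1ccccc1)(c1ccccc1)C(C)(C)C)Cc1ccc(OCc2ccccc2)cc1)O | intermediate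
11 | methyl (5S,6R)-2-[4-(benzyloxy)-3-methoxybenzylidene]-7-[4-(benzyloxy)phenyl]-6-(tert-butyldiphenylsilyloxy)-5-hydroxy-3-oxoheptanoate (E/Z mixture; not isolated) | COC(=O)C(=Cc1ccc(OCc2ccccc2)c(OC)c1)C(=O)C[C@@H]([C@H](O[Si](c1ccccc1)(c1ccccc1)C(C)(C)C)Cc1ccc(OCc2ccccc2)cc1)O | intermediate
12 | methyl (2S,6S)-2-[4-(benzyloxy)-3-methoxyphenyl]-6-[(1R)-2-[4-(benzyloxy)phenyl]-1-(tert-butyldiphenylsilyloxy)ethyl]-4-hydroxy-5,6-dihydro-2H-pyran-3-carboxylate (2,6-cis; enol tautomer) | COc1cc([C@H]2C(C(=O)OC)=C(O)C[C@@H]([C@H](O[Si](c3ccccc3)(c3ccccc3)C(C)(C)C)Cc3ccc(OCc4ccccc4)cc3)O2)ccc1OCc1ccccc1 | intermediate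
13 | (2S,6S)-2-[4-(benzyloxy)-3-methoxyphenyl]-6-[(1R)-2-[4-(benzyloxy)phenyl]-1-(tert-butyldiphenylsilyloxy)ethyl]-4-hydroxy-5,6-dihydro-2H-pyran-3-carboxylic acid (2,6-cis; enol tautomer; not isolated) | COc1cc([C@H]2C(C(=O)O)=C(O)C[C@@H]([C@H](O[Si](c3ccccc3)(c3ccccc3)C(C)(C)C)Cc3ccc(OCc4ccccc4)cc3)O2)ccc1OCc1ccccc1 | intermediate
14 | (2R,6S)-2-[4-(benzyloxy)-3-methoxyphenyl]-6-[(1R)-2-[4-(benzyloxy)phenyl]-1-(tert-butyldiphenylsilyloxy)ethyl]tetrahydro-4H-pyran-4-one (2,6-cis) | COc1cc([C@H]2CC(=O)C[C@@H]([C@H](O[Si](c3ccccc3)(c3ccccc3)C(C)(C)C)Cc3ccc(OCc4ccccc4)cc3)O2)ccc1OCc1ccccc1 | intermediate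
15 | (2R,4R,6S)-2-[4-(benzyloxy)-3-methoxyphenyl]-6-[(1R)-2-[4-(benzyloxy)phenyl]-1-(tert-butyldiphenylsilyloxy)ethyl]tetrahydro-2H-pyran-4-ol (all-cis ring) | COc1cc([C@H]2C[C@@H](O)C[C@@H]([C@H](O[Si](c3ccccc3)(c3ccccc3)C(C)(C)C)Cc3ccc(OCc4ccccc4)cc3)O2)ccc1OCc1ccccc1 | intermediate
16 | (2R,4R,6S)-2-[4-(benzyloxy)-3-methoxyphenyl]-6-[(1R)-2-[4-(benzyloxy)phenyl]-1-hydroxyethyl]tetrahydro-2H-pyran-4-ol | COc1cc([C@H]2C[C@@H](O)C[C@@H]([C@H](O)Cc3ccc(OCc4ccccc4)cc3)O2)ccc1OCc1ccccc1 | intermediate
17 | (2R,4R,6S)-2-(4-hydroxy-3-methoxyphenyl)-6-[(1R)-1-hydroxy-2-(4-hydroxyphenyl)ethyl]tetrahydro-2H-pyran-4-ol | COc1cc([C@H]2C[C@@H](O)C[C@@H]([C@H](O)Cc3ccc(O)cc3)O2)ccc1O | target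

Total step count: 11 (steps 1–2 for the diene, steps 3–6 for the aldehyde, steps 7–11 for the union and finish).
Longest linear sequence: 9 steps (4 → 17, steps 3–11).

Steps most likely to fail

Step 7. What may go wrong: partial bridging of the α-oxygen by titanium, which erodes the Felkin facial selectivity at C5; a slow Knoevenagel condensation of the electron-rich aldehyde, during which the acid strips silyl or benzyl groups; and incomplete cis/trans equilibration. Fallback (sets out from 8 and 9, comes back at 14, so steps 7 and 8 are both replaced): the ring is assembled in a different order. Aldehyde 9 is condensed with acetone (aq. NaOH, Claisen–Schmidt) to (E)-4-[4-(benzyloxy)-3-methoxyphenyl]but-3-en-2-one F1. The methyl group of F1 is its only enolisable position, so Me3SiOTf/Et3N (CH2Cl2, 0 °C) should give (E)-1-[4-(benzyloxy)-3-methoxyphenyl]-3-(trimethylsilyloxy)buta-1,3-diene F2. A Mukaiyama aldol addition of F2 to 8 under BF3·OEt2 at −78 °C, a Lewis acid with a single free coordination site and therefore unable to chelate, should give the anti hydroxy enone (1E,5S,6R)-1-[4-(benzyloxy)-3-methoxyphenyl]-7-[4-(benzyloxy)phenyl]-6-(tert-butyldiphenylsilyloxy)-5-hydroxyhept-1-en-3-one F3. Base-catalysed, equilibrating 6-endo oxa-Michael closure (DBU, CH2Cl2, rt) should then give the 2,6-cis ketone 14 without any ester to remove.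

Step 8. What may go wrong: retro-oxa-Michael ring opening at 160 °C with epimerisation at C1 or C5, or loss of the silyl ether in hot wet DMF. Fallback (sets out from 8 and 9, comes back at 14): the ester is changed so that it leaves at room temperature. Commercial allyl acetoacetate is silylated (Me3SiCl, Et3N) to allyl 3-(trimethylsilyloxy)but-2-enoate F4 and then (LiN(i-Pr)2; Me3SiCl) to 1-(allyloxy)-1,3-bis(trimethylsilyloxy)buta-1,3-diene F5. F5 takes the place of 3 in the protocol of step 7 with 8 and 9 and should give allyl (2S,6S)-2-[4-(benzyloxy)-3-methoxyphenyl]-6-[(1R)-2-[4-(benzyloxy)phenyl]-1-(tert-butyldiphenylsilyloxy)ethyl]-4-hydroxy-5,6-dihydro-2H-pyran-3-carboxylate F6. Catalytic Pd(PPh3)4 (zerovalent palladium) with morpholine in THF at rt removes the allyl group (Tsuji–Trost deallylation), and keto acid 13 loses CO2 at that temperature to give 14.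

Step 6. What may go wrong: over-reduction to the primary alcohol and epimerisation of the α-silyloxy aldehyde during work-up or storage. Fallback (sets out from 7, comes back at 8): the ester is reduced completely with LiBH4 (THF–MeOH, 0 °C) to (R)-3-[4-(benzyloxy)phenyl]-2-(tert-butyldiphenylsilyloxy)propan-1-ol F7. F7 is then oxidised under NaHCO3-buffered Dess–Martin conditions (CH2Cl2, rt) to 8 immediately before step 7; neither operation can overshoot, and the buffered oxidation should not touch the α-centre.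

Further compounds
F1 | step 7 | (E)-4-[4-(benzyloxy)-3-methoxyphenyl]but-3-en-2-one | CC(=O)/C=C/c1ccc(OCc2ccccc2)c(OC)c1
F2 | step 7 | (E)-1-[4-(benzyloxy)-3-methoxyphenyl]-3-(trimethylsilyloxy)buta-1,3-diene | C=C(O[Si](C)(C)C)/C=C/c1ccc(OCc2ccccc2)c(OC)c1
F3 | step 7 | (1E,5S,6R)-1-[4-(benzyloxy)-3-methoxyphenyl]-7-[4-(benzyloxy)phenyl]-6-(tert-butyldiphenylsilyloxy)-5-hydroxyhept-1-en-3-one | COc1cc(/C=C/C(=O)C[C@@H]([C@H](O[Si](c2ccccc2)(c2ccccc2)C(C)(C)C)Cc2ccc(OCc3ccccc3)cc2)O)ccc1OCc1ccccc1
F4 | step 8 | allyl 3-(trimethylsilyloxy)but-2-enoate (E/Z mixture) | C=CCOC(=O)C=C(C)O[Si](C)(C)C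
F5 | step 8 | 1-(allyloxy)-1,3-bis(trimethylsilyloxy)buta-1,3-diene (E/Z mixture) | C=CCOC(O[Si](C)(C)C)=CC(O[Si](C)(C)C)=C
F6 | step 8 | allyl (2S,6S)-2-[4-(benzyloxy)-3-methoxyphenyl]-6-[(1R)-2-[4-(benzyloxy)phenyl]-1-(tert-butyldiphenylsilyloxy)ethyl]-4-hydroxy-5,6-dihydro-2H-pyran-3-carboxylate (2,6-cis; enol tautomer) | COc1cc([C@H]2C(C(=O)OCC=C)=C(O)C[C@@H]([C@H](O[Si](c3ccccc3)(c3ccccc3)C(C)(C)C)Cc3ccc(OCc4ccccc4)cc3)O2)ccc1OCc1ccccc1
F7 | step 6 | (R)-3-[4-(benzyloxy)phenyl]-2-(tert-butyldiphenylsilyloxy)propan-1-ol | CC(C)(C)[Si](c1ccccc1)(c1ccccc1)O[C@H](Cc1ccc(OCc2ccccc2)cc1)CO
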